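**Wednesday's books.** Wednesday's run is my ledger for substrate, the limiting reagent in the new flask, whose 1.0 mM is less than either nucleophile brings.

| flask | substrate | first nucleophile | solid second nucleophile | remark | time |
|---|---|---|---|---|---|
| Wednesday's | 1 mM | 2.4 equiv | 2 equiv | run made earlier |  |
| flask | 1.0 mM | 1.20 equiv | 2.00 equiv |  | 3.0 min |

- Wednesday's (time / s: target / %, substrate / %): 10.0: 26.2, 66.5; 15.0: 37.5, 54.9; 20.0: 46.7, 45.5; 25.0: 53.5, 36.1; 30.0: 59.3, 30.5; 40.0: 65.2, 20.4

(each reading ± 0.5 percentage points)

- what was read earlier has a scatter of 0.5 percentage points, one standard deviation
- at the start none of the solid second nucleophile is in solution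

1. the moment within 3.0 min at which there is most target
2. the amount of target, in percent of the substrate charged, at that time
3. the first time at which target reaches 43%, in the same percent, in min

**The entries.** At 40.0 s the readings show 20.4% as substrate and 65.2% as target, so 14.4% sits in neither column; at 20.0 s that gap reads 7.80%.

**The clock.** The last substrate reading gives 25.2 s, the substrate time constant: the time τ in the closed form c(substrate) = charge × exp(−t/τ). It predicts 45.2% at 20.0 s, against 45.5% read. I assume that half the first nucleophile leaves this clock unchanged.

**My reckoning.** The new flask should then keep 0.0782% as substrate at 3.0 min. If the gap stays as read, target reaches the asked level at 0.297 min.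

**The forecast.** The forecast gives 66% at 0.9 min and the level at 0.31 min, holding that “halving it should barely change the early kinetics”. Its time for the level is slightly later than mine.

**The result.** The flask gives 62.0% at 1.02 min and reaches the level at 0.373 min, later than both estimates.

    substrate → intermediate (k = 0.0400 /s)
    first nucleophile + intermediate → target (k = 220 /M/s)
    second nucleophile + intermediate → other capture product (k = 52.0 /M/s)
    second nucleophile + target → over-reaction product (k = 11.0 /M/s)
    substrate → decomposition product (k = 5.30 × 10⁻⁶ /s)
    solid second nucleophile ⇌ second nucleophile, rate k6*(cs6 - [second nucleophile]) while solid is left; crystals form when [second nucleophile] > cs6 (solubility = 0.560 mM, k = 0.120 /s)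

**What ran.** At 0.442 min the flask makes target 5.03 times faster than it uses it up, each step taken net. At 1.02 min the flask holds 8.67% of substrate, where the clock gives 8.82%. From 1.02 min to 3.00 min in the flask, over-reaction product grows from 14.7% to 49.7% and target falls from 62.0% to 36.3%, and at 3.00 min substrate stands at 0.0746% against the reckoned 0.0782%. The neighbour with 0.25 mM of substrate also keeps 0.0746% at that time, yet its best target is 48.3%, lower than in this flask.

The earlier runs and the new flask stem from a simulated flask with made-up constants; scatter was added.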